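We chose to follow the fraction of substrate left, not the fraction of target made. If the suspect step from substrate and reagent in the reaction phase to target runs, the slope of ln(fraction left) against time is proportional to c(reagent in the reaction phase), a pseudo-first-order constant, and the later fate of target does not enter it.

- theta: substrate 0.50 M; reagent in the second phase 0.95 equiv; the very flask that is asked about, followed so far
- flask: substrate 0.50 M; reagent in the second phase 0.950 equiv; time 20 min; volume of the second phase over the first 2.0

theta run (percent of the substrate charged)

| time / min | target / % | substrate / % |
|---|---|---|
| 2.50 | 0.7 | 98.9 |
| 5.00 | 1.1 | 97.9 |
| 8.00 | 1.6 | 94.9 |
| 10.0 | 3.9 | 93.4 |

(standard deviation of a reading: 0.5 percentage points)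

- amount of target and product in the second phase together at 20 min, in percent of the substrate charged
- part of the substrate charged that has reacted at 20 min

- what is said of target includes product in the second phase
- in the second phase: reagent in the second phase, product in the second phase; everything else is in the first
- charges count per volume of the first phase; a concentration in a rate is the amount of a species over the volume of its own phase; every rate counts per litre of the first phase
- on the list of suspects stand: target <-> product in the second phase; target <-> isomer of the product; reagent in the reaction phase <-> reagent in the second phase; substrate + reagent in the reaction phase -> target; target -> decomposed product
- the earlier runs hold the two phases in the same ratio of volumes as the flask asked about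

Two chemists dispute this flask. The first holds that one constant has ruled since the start: the substrate left at 10.0 min gives 0.00683 /min, hence 12.8% reacted at 20 min. The second objects that the reagent was charged to the second phase, so c(reagent in the reaction phase) started from nothing and climbs. Up to 5.00 min the constant reads 0.00424 /min. The stretch after it defines the late loss constant, the ln of the ratio of the two substrate readings over the time between them: 0.00941 /min, higher than the early reading. The second keeps the exponent reached at 10.0 min and adds this constant for the remaining time, which gives 0.162, or 15.0% reacted. The first answers that two readings, each with a scatter of 0.5 percentage points, make a wide slope. True, but we commit to the second reckoning.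

The forecast, from the same readings, gives 15% reacted and 7.5% of target, and says the loss “fits reagent slowly building up in the reaction phase by transfer from the second phase”.

The flask gives 16.1% reacted and 6.70% of target and product in the second phase together, nearer the second reckoning than the first.

    target ⇌ product in the second phase, rate k1*([target] - [product in the second phase]/K1) per volume of the first phase (partition coefficient = 2.60, kL = 0.00450 /s)
    target ⇌ isomer of the product (K = 7.30, k = 0.00710 /s)
    reagent in the reaction phase ⇌ reagent in the second phase, rate k3*([reagent in the reaction phase] - [reagent in the second phase]/K3) per volume of the first phase (partition coefficient = 0.790, kL = 3.80 × 10⁻⁴ /s)
    substrate + reagent in the reaction phase → target (k = 0.00630 /M/s)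
    target → decomposed product (k = 0.00150 /s)

In this flask c(reagent in the reaction phase) is 0.0110 M at 2.00 min, 0.0268 M at 10.0 min and 0.0290 M at 20.0 min. A single constant, the first chemist's view, has its region after 10.0 min, but there the substrate of this flask falls with 0.0107 /min, above his 0.00683 /min. Carried on to 200 min, the late constant gives 84.4% reacted; the flask gives 81.1%.

At 0.20 M of substrate, with the same equivalents, the reagent charge shrinks too. The same exponent gives 15.0% if c(reagent in the reaction phase) holds, and 6.29% if it shrinks with the charge. The computed neighbour flask has 10.3% reacted, between the two, with 4.39% of target.

(The earlier runs and the new flask were computed for an exercise; noise was put on by code.)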